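(The readings come from a simulation with constants of no real substance; scatter was added.)

The west run leaves 70% of its substrate unreacted at 4.00 h, and its target gains 3 percentage points in the last hour against 11% in the first, so substrate is not the limiting reagent there. Its last target reading stands at 0.704 M, which gives 50.3% as the partner yield, the target formed at the stall per coupling partner charged.

| setting | north-west | west | south-west | Wednesday's | Sunday's |
|---|---|---|---|---|---|
| substrate | 0.66 M | 2.2 M | 1.4 M | 1.4 M | 0.50 M |
| coupling partner | 1.4 M | 1.4 M | 1.4 M | 1.40 M | 1.40 M |
| capture agent | 0.070 M | 0.070 M | 0.070 M | 0.0700 M | 0.0700 M |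
| free catalyst | 28 mM | 28 mM | 20 mM | 28 mM | 20 mM |
| remark | run made earlier | run made earlier | run made earlier |  |  |
| time |  |  |  | 8.0 h | 8.0 h |

- north-west (time / h: target / %, substrate / %): 0.333: 5, 94; 0.667: 11, 88; 1.50: 22, 77; 4.00: 51, 51
- west (time / h: target / %, substrate / %): 1.00: 11, 86; 2.00: 22, 79; 3.00: 29, 71; 4.00: 32, 70
- south-west (time / h: target / %, substrate / %): 1.00: 9, 88; 2.00: 17, 79; 3.00: 24, 76; 4.00: 29, 69

(scatter of a reading: 1.5 percentage points)

- a reading or a percentage of target counts all its forms, free or not

1. the flask that ends with the higher amount of target, in percent of the substrate charged, or "neither" when 2 percentage points or less lies between them (Wednesday's / Sunday's / neither)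
2. final target, as a percentage of the substrate charged, in Wednesday's
3. final target, as a percentage of the substrate charged, in Sunday's

The objection is that no reading shows coupling partner, and that catalyst dying per turnover is a second possible source of a ceiling, one proportional to catalyst. The south-west run cannot choose: such a ceiling there is 0.503 M, and its 0.406 M lies below that. For Wednesday's the doubt matters less, since that flask carries the west run's charges of coupling partner and catalyst, so either view gives 50.3% of its substrate, provided its smaller substrate charge reaches the same stall within 8.0 h.

Sunday's is different: its 0.50 M of substrate lies below the partner ceiling and about level with the catalyst ceiling, so its rate counts. The last substrate reading of the north-west run gives a first-order constant of 0.168 h⁻¹; scaled to Sunday's catalyst it is 0.120 h⁻¹, and over 8.0 h that means 61.8%. But that constant was read over 4.00 h, a shorter time, and coupling partner may fall further over the longer one, so the figure probably sits on the high side. The trim must still eat a gap of 11 points to reverse the order.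

This reckoning gives 50.3% and 61.8%; the forecast gives 48% and 58%, and names Sunday's, saying “Sunday, with little substrate, stays below that ceiling”.

The simulation gives 51.4% in Wednesday's and 56.2% in Sunday's, so Sunday's ends higher.

    coupling partner + free catalyst ⇌ catalyst intermediate A (K = 1.30 M⁻¹, k = 0.00713 M⁻¹ s⁻¹)
    substrate + catalyst intermediate A ⇌ catalyst intermediate B (K = 2.00 M⁻¹, k = 0.00359 M⁻¹ s⁻¹)
    catalyst intermediate B → free catalyst + target (k = 0.0715 s⁻¹)
    coupling partner → decomposed reagent (k = 3.91 × 10⁻⁵ s⁻¹)
    catalyst intermediate B + capture agent → trapped intermediate (k = 8.32 × 10⁻⁴ M⁻¹ s⁻¹)
    crystals ⇌ target, rate k6*(cs6 - [target]) while solid is left; crystals form when [target] > cs6 (solubility = 1.00 M, k = 0.00239 s⁻¹)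

In Wednesday's, coupling partner enters catalyst intermediate A 3.1 times as fast as it decomposes at 1.98 h and 4.5 times at 8.00 h (forward step alone, the way back not counted), and the partner yield at 8.00 h comes to 51.4% against 50.3%, with 40.7% of the charge decomposed, 88.9% of the catalyst free, and trapping making no difference. The flask like Wednesday's but with 0.35 M of coupling partner comes by the partner yield to 12.6% and ends at 16.2%, with 3.2% of its coupling partner left.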